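The ring is opened at C7=C8 of the nine-membered carbocycle (C1–C9). The key step exploits the α-branched enal C7=C8–C20, whose ring-cis geometry puts C6 anti to C20. A silyl ynol ether on C9 and an aldehyde at C7 join by [2+2] cycloaddition and 4π ring opening. One operation closes the cyclononadiene, installs C7=C8 with the right geometry and brings C20 to the carboxyl level. The precursor is an acyclic, all-silyl-protected chain with the four stereocentres (C1, C2, C9, C10), the (E)-C4=C5 olefin, a β,γ-unsaturated C7 aldehyde and a C8≡C20 triisopropylsilyl ynol ether. It is built on two lactone templates from (R)-butadiene monoxide.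

Key step: step 18

Remark: locants C1–C20 are those of the target (ring C1–C9; C10 the side-chain CH; C18 its CH2O; C19 and C20 the carbons on C9 and C8). C7′ is the extra glycol carbon removed in step 17. Every acyclic and nine-membered compound from 18 on is (1R,2S,9R,10S).
Assumption: (R)-2-vinyloxirane is bought as the single enantiomer.
Assumption: (S)-TRIP is taken to direct Si-face propargyl transfer, as in the related allylboration; if the sense proves opposite, (R)-TRIP is used.
Assumption: (S)-glycidyl pivalate is bought; the racemate would serve, since its stereocentre is excised in step 17.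
Design note: the key-step substrate carries silyl ethers only (TES on O18, TBS on O2 and O19), graded for the end game and poorly Lewis-basic next to the ynol ether.

Step 1
Reactants: 1 (R)-butadiene monoxide; 2 trimethylsilylacetylene
Product: 4 (R)-2-[(trimethylsilyl)ethynyl]but-3-en-1-ol, via lithium (trimethylsilyl)acetylide 3 (not isolated)
Conditions: n-BuLi, THF, −78 °C; BF3·OEt2, then 1, −78 °C; H2O
Reagents that add atoms: none
Why: BF3-promoted alkynylation of a vinyl epoxide, in which the alkynyllithium should attack the activated allylic carbon in an SN2 sense, so the epoxide centre is inverted and becomes C9 with the required R configuration.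

Step 2
Reactants: 4 (R)-2-[(trimethylsilyl)ethynyl]but-3-en-1-ol
Product: 5 (R)-2-[(trimethylsilyl)ethynyl]but-3-en-1-yl acrylate
Conditions: acryloyl chloride, Et3N, CH2Cl2, 0 °C
Reagents that add atoms: acryloyl chloride, C=CC(=O)Cl
Why: O-acylation of a primary alcohol, which brings in C10 and C18.

Step 3
Reactants: 5 (R)-2-[(trimethylsilyl)ethynyl]but-3-en-1-yl acrylate
Product: 6 (R)-5-[(trimethylsilyl)ethynyl]-5,6-dihydro-2H-pyran-2-one
Conditions: (H2IMes)(PCy3)Cl2Ru=CHPh (5 mol%), CH2Cl2 (10 mM), 40 °C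
Reagents that add atoms: none
Why: ring-closing olefin metathesis of an acrylate onto a monosubstituted olefin is a standard entry to six-membered unsaturated lactones, and the silyl-capped alkyne is a poor enyne-metathesis partner.

Step 4
Reactants: 6 (R)-5-[(trimethylsilyl)ethynyl]-5,6-dihydro-2H-pyran-2-one
Product: 7 (4S,5R)-4-ethenyl-5-[(trimethylsilyl)ethynyl]oxan-2-one (4,5-trans)
Conditions: CH2=CHMgBr (2.2 equiv), CuI (1.1 equiv), THF, −78 → −40 °C; 1 M HCl
Reagents that add atoms: vinylmagnesium bromide, C=C[Mg]Br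
Why: conjugate addition of a vinyl cuprate to the enoate, where attack anti to the neighbouring alkynyl group on the half-chair should set C1 trans to C9.

Step 5
Reactants: 7 (4S,5R)-4-ethenyl-5-[(trimethylsilyl)ethynyl]oxan-2-one
Product: 9 (4R,5R)-2-oxo-5-[(trimethylsilyl)ethynyl]oxane-4-carbaldehyde, via ozonide 8 (not isolated)
Conditions: O3, CH2Cl2, −78 °C (Sudan Red 7B end point); PPh3, −78 °C → rt
Reagents that add atoms: ozone, [O-][O+]=O
Why: ozonolysis with reductive work-up, in which the monosubstituted alkene reacts far faster than the silylalkyne; the cleavage is placed here, before any trisubstituted olefin is in the molecule.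

Step 6
Reactants: 9 (4R,5R)-2-oxo-5-[(trimethylsilyl)ethynyl]oxane-4-carbaldehyde; 10 allenylboronic acid pinacol ester
Product: 12 (4R,5S)-4-[(2R)-1-hydroxy-4-(trimethylsilyl)but-3-yn-2-yl]-5-(prop-2-yn-1-yl)oxolan-2-one (4,5-cis γ-lactone), via δ-lactone alcohol 11 (not isolated)
Conditions: (S)-TRIP (10 mol%), 4 Å MS, toluene, −20 °C; aq. NaHCO3; then CSA (10 mol%), CH2Cl2, rt
Reagents that add atoms: none
Why: chiral phosphoric acid-catalysed propargylboration through a closed six-membered transition state (SE2′ transfer from the allenylboronate), in which the catalyst should direct Si-face attack and set C2 as S; acid-catalysed translactonisation then moves the acyl group to the new C2 hydroxyl, giving the more stable five-membered lactone and freeing O19.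

Step 7
Reactants: 12 γ-lactone alcohol
Product: 13 (4R,5S)-4-[(2R)-1-[(tert-butyldimethylsilyl)oxy]-4-(trimethylsilyl)but-3-yn-2-yl]-5-(prop-2-yn-1-yl)oxolan-2-one
Conditions: TBSCl, imidazole, CH2Cl2, 0 °C → rt
Reagents that add atoms: tert-butyldimethylsilyl chloride, CC(C)(C)[Si](C)(C)Cl
Why: silylation of the primary alcohol, which also drains any δ-lactone left in equilibrium because only the γ-lactone offers an unhindered primary hydroxyl.

Step 8
Reactants: 14 5-bromo-2-methylpent-2-ene
Product: 15 5-iodo-2-methylpent-2-ene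
Conditions: NaI, acetone, reflux
Reagents that add atoms: sodium iodide, [Na+].[I-]
Why: Finkelstein halide exchange, driven by precipitation of sodium bromide.

Step 9
Reactants: 13 γ-lactone TBS ether; 15 5-iodo-2-methylpent-2-ene
Product: 17 (3S,4S,5S)-4-[(2R)-1-[(tert-butyldimethylsilyl)oxy]-4-(trimethylsilyl)but-3-yn-2-yl]-3-(4-methylpent-3-en-1-yl)-5-(prop-2-yn-1-yl)oxolan-2-one (3,4-trans, 4,5-cis), via dilithio enolate–acetylide 16 (not isolated)
Conditions: LDA (2.2 equiv), THF, −78 °C; 15, DMPU, −78 → −40 °C; H2O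
Reagents that add atoms: none
Why: alkylation of a γ-butyrolactone enolate, where the C1 and C2 substituents occupy the same ring face, so the iodide should enter from the other face and set C10 trans to the C1 branch; the lithium acetylide should not react with an unactivated iodide at this temperature.

Step 10
Reactants: 17 alkylated γ-lactone
Product: 18 diol (O18–H and O2–H free, O19 TBS, C4≡C5H, C8≡C20–SiMe3)
Conditions: LiBH4, MeOH (1 equiv), THF, 0 °C → rt
Reagents that add atoms: none
Why: borohydride reduction of the lactone to the 1,4-diol releases C18 as a primary and C2 as a hindered secondary alcohol without touching alkynes or silyl groups.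

Step 11
Reactants: 18 diol
Product: 20 tris-silyl diyne (O18 TES, O2 TBS, O19 TBS), via C18 triethylsilyl ether 19 (not isolated)
Conditions: TESCl (1.05 equiv), 2,6-lutidine, DMAP (cat.), CH2Cl2, −78 → −40 °C; then TBSOTf, −78 → 0 °C
Reagents that add atoms: chlorotriethylsilane, CC[Si](Cl)(CC)CC; tert-butyldimethylsilyl triflate, CC(C)(C)[Si](C)(C)OS(=O)(=O)C(F)(F)F
Why: sequential silylation by steric discrimination, where the chlorosilane should take only the primary O18 at low temperature and the silyl triflate then caps the hindered O2.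

Step 12
Reactants: 20 tris-silyl diyne
Product: 23 (7S)-hydroxy pivalate (C4(Me)=C5 E; C7–OH, C7′–OPiv), via alkenylalane 21 (not isolated), via lithium alkenylalanate 22 (not isolated)
Conditions: AlMe3, Cp2ZrCl2 (25 mol%), CH2Cl2, 0 °C → rt; evaporate; n-BuLi, hexane–THF, −78 °C; (S)-glycidyl pivalate, −78 → 0 °C; Rochelle salt
Reagents that add atoms: trimethylaluminium, C[Al](C)C; (S)-glycidyl pivalate, CC(C)(C)C(=O)OC[C@@H]1CO1
Why: Negishi carboalumination adds methyl and aluminium syn across the terminal C4≡C5 alkyne (methyl to C4; the silyl-capped C8≡C20 alkyne is inert), and the derived alanate opens the epoxide at its CH2 terminus with retention of alkene geometry, giving the (E)-C4=C5 olefin and C6–C7 with a glycol as latent aldehyde.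

Step 13
Reactants: 23 hydroxy pivalate
Product: 24 C7,C7′-bis-pivalate
Conditions: PivCl, pyridine, DMAP (cat.), CH2Cl2, 0 °C → rt
Reagents that add atoms: pivaloyl chloride, CC(C)(C)C(=O)Cl
Why: acylation of the secondary alcohol; pivalates have no α-hydrogen and are hindered, so they should survive the amide base and peroxide of step 15.

Step 14
Reactants: 24 C7,C7′-bis-pivalate
Product: 25 terminal alkyne (C8≡C20–H) bis-pivalate
Conditions: K2CO3 (0.3 equiv), MeOH–THF, 0 °C → rt
Reagents that add atoms: none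
Why: base-catalysed methanolysis of the alkynyl C–Si bond, under which pivalates and alkyl silyl ethers are stable.

Step 15
Reactants: 25 terminal alkyne bis-pivalate
Product: 28 triisopropylsilyl ynol ether bis-pivalate (C8≡C20–OTIPS), via lithium acetylide 26 (not isolated), via lithium ynolate 27 (not isolated)
Conditions: LiHMDS, THF, −78 °C; t-BuOOLi (from t-BuOOH, LiHMDS), −78 → 0 °C; TIPSOTf, −78 °C
Reagents that add atoms: lithium tert-butyl peroxide, CC(C)(C)OO[Li]; triisopropylsilyl triflate, CC(C)[Si](C(C)C)(C(C)C)OS(=O)(=O)C(F)(F)F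
Why: oxidation of a lithium acetylide by the electrophilic oxygen of a lithium alkyl peroxide gives the ynolate, which a bulky silyl triflate traps on oxygen as a chromatographable silyl ynol ether.

Step 16
Reactants: 28 ynol ether bis-pivalate
Product: 29 ynol ether C7,C7′-diol
Conditions: DIBAL-H (5 equiv), CH2Cl2, −78 °C; Rochelle salt
Reagents that add atoms: none
Why: reductive cleavage of both esters by hydride at low temperature uses no acid, fluoride or electrophile, so the ynol ether and the silyl ethers should be left alone.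

Step 17
Reactants: 29 ynol ether diol
Product: 30 key-step precursor (C7 aldehyde, C8≡C20–OTIPS, O18 TES, O2 TBS, O19 TBS)
Conditions: NaIO4 on silica gel, CH2Cl2, 0 °C → rt
Reagents that add atoms: none
Why: periodate glycol cleavage releases the β,γ-unsaturated aldehyde under neutral conditions, so no base can move the C4=C5 olefin into conjugation and no electrophilic oxidant meets the ynol ether.

Step 18
Reactants: 30 key-step precursor
Product: 32 cyclonona-4,7-diene C20 triisopropylsilyl ester, via siloxy-oxetene 31 (not isolated)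
Conditions: AgNTf2 (10 mol%), 4 Å MS, CH2Cl2, slow addition to 1 mM, −20 °C → rt
Reagents that add atoms: none
Why: Proposed new method: silver(I) activates the electron-rich ynol ether, whose carbon C8 attacks the C7 aldehyde (9-exo-dig at the alkyne, exo-trig at the carbonyl) to give a silyl ketenium that closes on the aldehyde oxygen to the siloxy-oxetene 31, and conrotatory 4π opening then breaks C7–O and delivers C7=C8 with C20 as a silyl ester. The closest known reaction types are the silver-catalysed intermolecular olefination of aldehydes by siloxyalkynes and the acid-catalysed ring-closing ynol ether–carbonyl metathesis that gives five- to seven-membered cycloalkenecarboxylates; a nine-membered closure has not been shown. No stereocentre is formed; the olefin geometry follows from outward rotation of C6 at C7, which is both the preference of an alkyl group and the only sense the ring allows, so C6 ends anti to C20. The step needs ring closure to outrun oligomerisation and the C4=C5 olefin to stay in place: millimolar concentration, the rigid (E)-C4=C5 unit, the three branched centres C1, C2 and C9 that fold the chain, and the absence of base or protic acid should serve this. Only hindered silyl ethers flank the reacting termini, so no Lewis-basic oxygen should intercept the ketenium.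

Step 19
Reactants: 32 cyclononadiene silyl ester
Product: 33 C20 allylic alcohol
Conditions: DIBAL-H (3 equiv), CH2Cl2, −78 °C; Rochelle salt
Reagents that add atoms: none
Why: hydride reduction of the silyl enoate, in which DIBAL-H adds 1,2 so that C20 reaches the alcohol level without conjugate reduction.

Step 20
Reactants: 33 C20 allylic alcohol
Product: 34 C20 tert-butyldimethylsilyl ether
Conditions: TBSCl, imidazole, CH2Cl2, 0 °C → rt
Reagents that add atoms: tert-butyldimethylsilyl chloride, CC(C)(C)[Si](C)(C)Cl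
Why: silylation of the primary allylic alcohol gives O19 and O20 the same group, so both can be released together later.

Step 21
Reactants: 34 C20 TBS ether
Product: 35 C18 alcohol
Conditions: PPTS (20 mol%), MeOH–CH2Cl2, 0 °C
Reagents that add atoms: none
Why: acid-catalysed methanolysis distinguishes silyl ethers by bulk, so the primary triethylsilyl ether on O18 should be cleaved while the three TBS ethers stay.

Step 22
Reactants: 35 C18 alcohol
Product: 36 C18 acetate
Conditions: Ac2O, pyridine, DMAP (cat.), CH2Cl2, 0 °C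
Reagents that add atoms: acetic anhydride, CC(=O)OC(C)=O
Why: acetylation of the only free hydroxyl installs the C18 acetate before C19 is oxidised, which rules out a six-membered lactol between O18 and C19.

Step 23
Reactants: 36 C18 acetate
Product: 37 C19,C20-diol (O2 still TBS)
Conditions: HF·pyridine, pyridine, THF, 0 °C
Reagents that add atoms: none
Why: buffered fluoride desilylation should remove the two primary TBS ethers much faster than the hindered secondary one on O2, and the acetate is stable.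

Step 24
Reactants: 37 C19,C20-diol
Product: 39 O2-TBS dialdehyde, via bis(alkoxysulfonium) chloride 38 (not isolated)
Conditions: (COCl)2, DMSO, CH2Cl2, −78 °C; Et3N, −78 → −40 °C
Reagents that add atoms: none
Why: Swern oxidation converts both hydroxyls to alkoxysulfonium ions before base is added, so neither aldehyde meets a free neighbouring hydroxyl and no lactol or lactone can form; brief cold exposure to Et3N should spare the epimerisable C9 centre.

Step 25
Reactants: 39 O2-TBS dialdehyde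
Product: 40 target CNP0284729.1
Conditions: HF·pyridine, THF, 0 °C → rt
Reagents that add atoms: none
Why: fluoride cleavage of the last silyl ether under mildly acidic, base-free conditions, chosen because the C9 formyl centre epimerises under base; the acetate and both aldehydes should tolerate it.

Compound list
1 | (R)-butadiene monoxide [(2R)-2-ethenyloxirane] | C=C[C@@H]1CO1 | starting material
2 | trimethylsilylacetylene | C#C[Si](C)(C)C | starting material
3 | lithium (trimethylsilyl)acetylide | [Li]C#C[Si](C)(C)C | intermediate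
4 | (R)-2-[(trimethylsilyl)ethynyl]but-3-en-1-ol | OC[C@@H](C#C[Si](C)(C)C)C=C | intermediate
5 | (R)-2-[(trimethylsilyl)ethynyl]but-3-en-1-yl acrylate | C=CC(=O)OC[C@@H](C#C[Si](C)(C)C)C=C | intermediate
6 | (R)-5-[(trimethylsilyl)ethynyl]-5,6-dihydro-2H-pyran-2-one | O=C1C=C[C@H](C#C[Si](C)(C)C)CO1 | intermediate
7 | (4S,5R)-4-ethenyl-5-[(trimethylsilyl)ethynyl]oxan-2-one | O=C1C[C@@H](C=C)[C@H](C#C[Si](C)(C)C)CO1 | intermediate
8 | 1,2,4-trioxolane (ozonide) of 7 | O=C1C[C@@H](C2OCOO2)[C@H](C#C[Si](C)(C)C)CO1 | intermediate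
9 | (4R,5R)-2-oxo-5-[(trimethylsilyl)ethynyl]oxane-4-carbaldehyde | O=C1C[C@@H](C=O)[C@H](C#C[Si](C)(C)C)CO1 | intermediate
10 | allenylboronic acid pinacol ester | C=C=CB1OC(C)(C)C(C)(C)O1 | starting material
11 | (4R,5R)-4-[(1S)-1-hydroxybut-3-yn-1-yl]-5-[(trimethylsilyl)ethynyl]oxan-2-one | O=C1C[C@@H]([C@@H](O)CC#C)[C@H](C#C[Si](C)(C)C)CO1 | intermediate
12 | (4R,5S)-4-[(2R)-1-hydroxy-4-(trimethylsilyl)but-3-yn-2-yl]-5-(prop-2-yn-1-yl)oxolan-2-one | O=C1C[C@H]([C@H](C#C[Si](C)(C)C)CO)[C@H](CC#C)O1 | intermediate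
13 | (4R,5S)-4-[(2R)-1-[(tert-butyldimethylsilyl)oxy]-4-(trimethylsilyl)but-3-yn-2-yl]-5-(prop-2-yn-1-yl)oxolan-2-one | O=C1C[C@H]([C@H](C#C[Si](C)(C)C)CO[Si](C)(C)C(C)(C)C)[C@H](CC#C)O1 | intermediate
14 | 5-bromo-2-methylpent-2-ene | CC(C)=CCCBr | starting material
15 | 5-iodo-2-methylpent-2-ene | CC(C)=CCCI | intermediate
16 | dilithio lactone enolate–acetylide of 13 | [Li]OC1=C[C@H]([C@H](C#C[Si](C)(C)C)CO[Si](C)(C)C(C)(C)C)[C@H](CC#C[Li])O1 | intermediate
17 | (3S,4S,5S)-4-[(2R)-1-[(tert-butyldimethylsilyl)oxy]-4-(trimethylsilyl)but-3-yn-2-yl]-3-(4-methylpent-3-en-1-yl)-5-(prop-2-yn-1-yl)oxolan-2-one | O=C1[C@@H](CCC=C(C)C)[C@H]([C@H](C#C[Si](C)(C)C)CO[Si](C)(C)C(C)(C)C)[C@H](CC#C)O1 | intermediate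
18 | (1R,2S,9R,10S)-diol: O18–H, O2–H, O19 TBS, C4≡C5H, C8≡C20–SiMe3 | OC[C@@H](CCC=C(C)C)[C@@H]([C@@H](O)CC#C)[C@H](C#C[Si](C)(C)C)CO[Si](C)(C)C(C)(C)C | intermediate
19 | C18 triethylsilyl ether of 18 | CC[Si](CC)(CC)OC[C@@H](CCC=C(C)C)[C@@H]([C@@H](O)CC#C)[C@H](C#C[Si](C)(C)C)CO[Si](C)(C)C(C)(C)C | intermediate
20 | tris-silyl diyne: O18 TES, O2 TBS, O19 TBS | CC[Si](CC)(CC)OC[C@@H](CCC=C(C)C)[C@@H]([C@@H](O[Si](C)(C)C(C)(C)C)CC#C)[C@H](C#C[Si](C)(C)C)CO[Si](C)(C)C(C)(C)C | intermediate
21 | (E)-alkenyl(dimethyl)alane: C4 methyl, Al on C5 | CC[Si](CC)(CC)OC[C@@H](CCC=C(C)C)[C@@H]([C@@H](O[Si](C)(C)C(C)(C)C)C/C(C)=C/[Al](C)C)[C@H](C#C[Si](C)(C)C)CO[Si](C)(C)C(C)(C)C | intermediate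
22 | lithium (E)-alkenyl(butyl)dimethylalanate | CC[Si](CC)(CC)OC[C@@H](CCC=C(C)C)[C@@H]([C@@H](O[Si](C)(C)C(C)(C)C)C/C(C)=C/[Al-](C)(C)CCCC)[C@H](C#C[Si](C)(C)C)CO[Si](C)(C)C(C)(C)C.[Li+] | intermediate
23 | (7S)-hydroxy pivalate: C7–OH, C7′–OPiv, (E)-C4=C5 | CC[Si](CC)(CC)OC[C@@H](CCC=C(C)C)[C@@H]([C@@H](O[Si](C)(C)C(C)(C)C)C/C(C)=C/C[C@H](O)COC(=O)C(C)(C)C)[C@H](C#C[Si](C)(C)C)CO[Si](C)(C)C(C)(C)C | intermediate
24 | C7,C7′-bis-pivalate, C8≡C20–SiMe3 | CC[Si](CC)(CC)OC[C@@H](CCC=C(C)C)[C@@H]([C@@H](O[Si](C)(C)C(C)(C)C)C/C(C)=C/C[C@H](OC(=O)C(C)(C)C)COC(=O)C(C)(C)C)[C@H](C#C[Si](C)(C)C)CO[Si](C)(C)C(C)(C)C | intermediate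
25 | bis-pivalate with terminal C8≡C20–H alkyne | CC[Si](CC)(CC)OC[C@@H](CCC=C(C)C)[C@@H]([C@@H](O[Si](C)(C)C(C)(C)C)C/C(C)=C/C[C@H](OC(=O)C(C)(C)C)COC(=O)C(C)(C)C)[C@H](C#C)CO[Si](C)(C)C(C)(C)C | intermediate
26 | lithium acetylide of 25 | CC[Si](CC)(CC)OC[C@@H](CCC=C(C)C)[C@@H]([C@@H](O[Si](C)(C)C(C)(C)C)C/C(C)=C/C[C@H](OC(=O)C(C)(C)C)COC(=O)C(C)(C)C)[C@H](C#C[Li])CO[Si](C)(C)C(C)(C)C | intermediate
27 | lithium ynolate (C8≡C20–OLi) | CC[Si](CC)(CC)OC[C@@H](CCC=C(C)C)[C@@H]([C@@H](O[Si](C)(C)C(C)(C)C)C/C(C)=C/C[C@H](OC(=O)C(C)(C)C)COC(=O)C(C)(C)C)[C@H](C#CO[Li])CO[Si](C)(C)C(C)(C)C | intermediate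
28 | triisopropylsilyl ynol ether bis-pivalate | CC[Si](CC)(CC)OC[C@@H](CCC=C(C)C)[C@@H]([C@@H](O[Si](C)(C)C(C)(C)C)C/C(C)=C/C[C@H](OC(=O)C(C)(C)C)COC(=O)C(C)(C)C)[C@H](C#CO[Si](C(C)C)(C(C)C)C(C)C)CO[Si](C)(C)C(C)(C)C | intermediate
29 | triisopropylsilyl ynol ether C7,C7′-diol | CC[Si](CC)(CC)OC[C@@H](CCC=C(C)C)[C@@H]([C@@H](O[Si](C)(C)C(C)(C)C)C/C(C)=C/C[C@H](O)CO)[C@H](C#CO[Si](C(C)C)(C(C)C)C(C)C)CO[Si](C)(C)C(C)(C)C | intermediate
30 | key-step precursor: acyclic ynol ether aldehyde (C7=O, C8≡C20–OTIPS, O18 TES, O2 TBS, O19 TBS) | CC[Si](CC)(CC)OC[C@@H](CCC=C(C)C)[C@@H]([C@@H](O[Si](C)(C)C(C)(C)C)C/C(C)=C/CC=O)[C@H](C#CO[Si](C(C)C)(C(C)C)C(C)C)CO[Si](C)(C)C(C)(C)C | intermediate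
31 | siloxy-oxetene fused at C7–C8 ([2+2] adduct) | CC[Si](CC)(CC)OC[C@@H](CCC=C(C)C)[C@H]1[C@@H](O[Si](C)(C)C(C)(C)C)C/C(C)=C/CC2OC(O[Si](C(C)C)(C(C)C)C(C)C)=C2[C@@H]1CO[Si](C)(C)C(C)(C)C | intermediate
32 | cyclonona-4,7-diene C20 triisopropylsilyl ester (4E; C6 anti to C20) | CC[Si](CC)(CC)OC[C@@H](CCC=C(C)C)[C@H]1[C@@H](O[Si](C)(C)C(C)(C)C)C/C(C)=C/C/C=C(/C(=O)O[Si](C(C)C)(C(C)C)C(C)C)[C@@H]1CO[Si](C)(C)C(C)(C)C | intermediate
33 | C20 allylic alcohol | CC[Si](CC)(CC)OC[C@@H](CCC=C(C)C)[C@H]1[C@@H](O[Si](C)(C)C(C)(C)C)C/C(C)=C/C/C=C(/CO)[C@@H]1CO[Si](C)(C)C(C)(C)C | intermediate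
34 | C20 TBS ether (O18 TES, O2/O19/O20 TBS) | CC[Si](CC)(CC)OC[C@@H](CCC=C(C)C)[C@H]1[C@@H](O[Si](C)(C)C(C)(C)C)C/C(C)=C/C/C=C(/CO[Si](C)(C)C(C)(C)C)[C@@H]1CO[Si](C)(C)C(C)(C)C | intermediate
35 | C18 alcohol (O2/O19/O20 TBS) | OC[C@@H](CCC=C(C)C)[C@H]1[C@@H](O[Si](C)(C)C(C)(C)C)C/C(C)=C/C/C=C(/CO[Si](C)(C)C(C)(C)C)[C@@H]1CO[Si](C)(C)C(C)(C)C | intermediate
36 | C18 acetate (O2/O19/O20 TBS) | CC(=O)OC[C@@H](CCC=C(C)C)[C@H]1[C@@H](O[Si](C)(C)C(C)(C)C)C/C(C)=C/C/C=C(/CO[Si](C)(C)C(C)(C)C)[C@@H]1CO[Si](C)(C)C(C)(C)C | intermediate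
37 | C19,C20-diol, C18 acetate, O2 TBS | CC(=O)OC[C@@H](CCC=C(C)C)[C@H]1[C@@H](O[Si](C)(C)C(C)(C)C)C/C(C)=C/C/C=C(/CO)[C@@H]1CO | intermediate
38 | bis(alkoxydimethylsulfonium) chloride of 37 | CC(=O)OC[C@@H](CCC=C(C)C)[C@H]1[C@@H](O[Si](C)(C)C(C)(C)C)C/C(C)=C/C/C=C(/CO[S+](C)C)[C@@H]1CO[S+](C)C.[Cl-].[Cl-] | intermediate
39 | O2-TBS dialdehyde | CC(=O)OC[C@@H](CCC=C(C)C)[C@H]1[C@@H](O[Si](C)(C)C(C)(C)C)C/C(C)=C/C/C=C(/C=O)[C@@H]1C=O | intermediate
40 | CNP0284729.1 | CC(=O)OC[C@@H](CCC=C(C)C)[C@H]1[C@@H](O)C/C(C)=C/C/C=C(/C=O)[C@@H]1C=O | target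

Total step count: 25. Longest linear sequence: 24 steps (steps 1–7 and 9–25; step 8 is a one-step side branch).

Steps most likely to fail

1. Step 18 (proposed new method). Oligomerisation through intermolecular ynol ether–aldehyde coupling may outrun the nine-membered closure, or the ketenium may be diverted before the oxetene forms. The fallback makes the C7–C8 bond by a Nozaki–Hiyama–Kishi cyclisation and sets out from 25. Markovnikov hydroiodination with B-iodo-9-BBN proceeds through the iodoalkenylborane F1, and protonolysis with acetic acid gives the 2-iodoalkene bis-pivalate F2. DIBAL-H then gives the iodo diol F3, and periodate on silica gives the iodo aldehyde F4. CrCl2 with catalytic NiCl2 in DMSO–THF at high dilution should close the ring to the exo-methylene allylic alcohol F5 (both C7 epimers serve). A Ph3SiOReO3-catalysed 1,3-transposition of the allylic alcohol moves the hydroxyl to C20 and the double bond into the ring as the less strained ring-cis C7=C8 olefin. This is 33, where the route resumes at step 20.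

2. Step 6. The catalyst may be overridden by the C1 stereocentre, giving poor facial selectivity at C2. The fallback inverts the unwanted epimer; it sets out from 9. The C2-epimeric δ-lactone alcohol F6 translactonises as before to the 4,5-trans γ-lactone F7, which is separated and silylated (TBSCl, imidazole) to F8. Brief LiOH hydrolysis in THF–water at 0 °C (short enough to spare the alkynylsilane) gives the hydroxy acid F9. Mitsunobu lactonisation (PPh3, DIAD, THF) closes the γ-lactone with inversion at C2 and returns to the route at 13.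

3. Step 12. Alkenyl transfer from the alanate to the substituted epoxide may be slow, or the pivalate carbonyl may be attacked. The fallback changes the nucleophile; it sets out from 20. After the same carboalumination, alane 21 is quenched with iodine to the (E)-vinyl iodide F10. Iodine–lithium exchange with t-BuLi in Et2O at −78 °C gives the alkenyllithium F11. BF3·OEt2-assisted opening of (S)-glycidyl pivalate at −78 °C, which should be faster than addition to the hindered ester, then returns to the route at 23.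

Further compounds
F1 | step 18 | iodoalkenyl-9-BBN adduct of 25 (B on C20, I on C8, cis) | CC[Si](CC)(CC)OC[C@@H](CCC=C(C)C)[C@@H]([C@@H](O[Si](C)(C)C(C)(C)C)C/C(C)=C/C[C@H](OC(=O)C(C)(C)C)COC(=O)C(C)(C)C)[C@H](/C(I)=C/B1C2CCCC1CCC2)CO[Si](C)(C)C(C)(C)C
F2 | step 18 | 2-iodoalkene bis-pivalate (C8(I)=C20H2) | CC[Si](CC)(CC)OC[C@@H](CCC=C(C)C)[C@@H]([C@@H](O[Si](C)(C)C(C)(C)C)C/C(C)=C/C[C@H](OC(=O)C(C)(C)C)COC(=O)C(C)(C)C)[C@H](C(I)=C)CO[Si](C)(C)C(C)(C)C
F3 | step 18 | 2-iodoalkene C7,C7′-diol | CC[Si](CC)(CC)OC[C@@H](CCC=C(C)C)[C@@H]([C@@H](O[Si](C)(C)C(C)(C)C)C/C(C)=C/C[C@H](O)CO)[C@H](C(I)=C)CO[Si](C)(C)C(C)(C)C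
F4 | step 18 | 2-iodoalkene C7 aldehyde | CC[Si](CC)(CC)OC[C@@H](CCC=C(C)C)[C@@H]([C@@H](O[Si](C)(C)C(C)(C)C)C/C(C)=C/CC=O)[C@H](C(I)=C)CO[Si](C)(C)C(C)(C)C
F5 | step 18 | nine-membered C7 allylic alcohol with exocyclic C8=C20H2 (C7 epimers) | CC[Si](CC)(CC)OC[C@@H](CCC=C(C)C)[C@H]1[C@@H](O[Si](C)(C)C(C)(C)C)C/C(C)=C/CC(O)C(=C)[C@@H]1CO[Si](C)(C)C(C)(C)C
F6 | step 6 | (4R,5R)-4-[(1R)-1-hydroxybut-3-yn-1-yl]-5-[(trimethylsilyl)ethynyl]oxan-2-one (C2 epimer of 11) | O=C1C[C@@H]([C@H](O)CC#C)[C@H](C#C[Si](C)(C)C)CO1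
F7 | step 6 | (4R,5R)-4-[(2R)-1-hydroxy-4-(trimethylsilyl)but-3-yn-2-yl]-5-(prop-2-yn-1-yl)oxolan-2-one (C2 epimer of 12) | O=C1C[C@H]([C@H](C#C[Si](C)(C)C)CO)[C@@H](CC#C)O1
F8 | step 6 | TBS ether of F7 | O=C1C[C@H]([C@H](C#C[Si](C)(C)C)CO[Si](C)(C)C(C)(C)C)[C@@H](CC#C)O1
F9 | step 6 | (3R,4R)-3-[(2R)-1-[(tert-butyldimethylsilyl)oxy]-4-(trimethylsilyl)but-3-yn-2-yl]-4-hydroxyhept-6-ynoic acid | OC(=O)C[C@@H]([C@H](O)CC#C)[C@H](C#C[Si](C)(C)C)CO[Si](C)(C)C(C)(C)C
F10 | step 12 | (E)-vinyl iodide (I on C5, methyl on C4) | CC[Si](CC)(CC)OC[C@@H](CCC=C(C)C)[C@@H]([C@@H](O[Si](C)(C)C(C)(C)C)C/C(C)=C/I)[C@H](C#C[Si](C)(C)C)CO[Si](C)(C)C(C)(C)C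
F11 | step 12 | (E)-alkenyllithium from F10 | CC[Si](CC)(CC)OC[C@@H](CCC=C(C)C)[C@@H]([C@@H](O[Si](C)(C)C(C)(C)C)C/C(C)=C/[Li])[C@H](C#C[Si](C)(C)C)CO[Si](C)(C)C(C)(C)C
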